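**Retrosynthetic overview** (drimane numbering: ring A = C1–C5 and C10; ring B = C5–C10; C11 = the OCH2 carbon on C9; C12 = the methyl on C8)
1. The aryl ether is made last by Mitsunobu coupling of the C11 alcohol with umbelliferone; C11 itself comes from a C9 ketone by methylenation and face-selective hydroboration.
2. Enabling feature: ring B holds the trisubstituted C7=C8 alkene next to C9, whose one-carbon branch can be carried as a ketone. Ring B is then a 2-methylcyclohex-2-enone, and C7 and C9 stand in a 1,5-relationship across the ring-fusion bond C5–C10.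
3. Key disconnection: both rings from one acyclic keto-enal. C5–C10 is formed by intramolecular Michael addition (closes ring A), then C7=C8 by aldol condensation (closes ring B), in the same pot.
4. The quaternary C4 leaves the enal without γ-hydrogens, so it can act only as an electrophile, and its gem-dimethyl group favours ring closure.
5. The keto-enal is assembled from a β-keto ester and acrolein (C1–C10), an asymmetric reverse prenylation (C3–C4, sets the C3 carbinol), decarboxylation and cross-metathesis (C5=C6).

Key step: step 6

Remark: 1 is taken as commercially available and used as the racemate; the centre it creates (later C10) stays a mixture until step 6 makes it trigonal. The acetate of the target is installed in step 3 and carried to the end, so no protecting group is used.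

**Step 1**
Reactants: 1 ethyl 2-methyl-3-oxopentanoate (racemic); 2 acrolein
Product: 3 ethyl 2-methyl-3-oxo-2-(3-oxopropyl)pentanoate (racemic)
Conditions: Et3N (10 mol%), MeCN, 0 °C → rt
Reagents that add atoms: none
Why: Amine-catalysed Michael addition of the only acidic carbon of the β-keto ester to acrolein should give the C1–C10 bond cleanly; the new quaternary centre is racemic and is erased later.

**Step 2**
Reactants: 3; 4 3-methylbuta-1,2-diene
Product: 7 ethyl 2-[(3R)-3-hydroxy-4,4-dimethylhex-5-en-1-yl]-2-methyl-3-oxopentanoate (both epimers at C2), via prenylborane 5 (not isolated), via borinate ester 6 (not isolated)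
Conditions: (−)-Ipc2BH [(−)-diisopinocampheylborane, from (+)-α-pinene], 4, THF, −25 → 0 °C; then 3, Et2O, −78 °C; then NaBO3·4H2O, H2O, rt
Reagents that add atoms: none
Why: Brown asymmetric reverse prenylboration through a closed chair transition state should deliver the tertiary allyl terminus to the Si face of the aldehyde (the sense that gives R-homoallylic alcohols from simple alkanals with this pinene series), setting the carbinol (later C3) as R and building the gem-dimethyl carbon, while the hindered ketone and the ester should not react at −78 °C.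

**Step 3**
Reactants: 7
Product: 8 ethyl 2-[(3R)-3-acetoxy-4,4-dimethylhex-5-en-1-yl]-2-methyl-3-oxopentanoate (both epimers at C2)
Conditions: Ac2O, pyridine, 4-(dimethylamino)pyridine (cat.), CH2Cl2, rt
Reagents that add atoms: acetic anhydride, CC(=O)OC(C)=O
Why: Nucleophile-catalysed acylation of the hindered secondary alcohol installs the acetate of the target and also blocks lactonisation onto the ester and hemiketal formation with the ketone.

**Step 4**
Reactants: 8
Product: 9 (4R)-3,3,7-trimethyl-8-oxodec-1-en-4-yl acetate (both epimers at C7)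
Conditions: LiCl, H2O (2 equiv), DMSO, 150 °C
Reagents that add atoms: none
Why: Krapcho dealkoxycarbonylation: chloride dealkylates the activated ethyl ester and the β-keto carboxylate loses CO2, while the unactivated, hindered acetate should survive the near-neutral medium.

**Step 5**
Reactants: 9; 10 (E)-but-2-enal
Product: 11 (2E,5R)-4,4,8-trimethyl-1,9-dioxoundec-2-en-5-yl acetate (both epimers at C8)
Conditions: RuCl2(H2IMes)(=CH-C6H4-2-O-i-Pr) (second-generation Hoveyda–Grubbs catalyst, 5 mol%), 10 (excess), CH2Cl2, 40 °C
Reagents that add atoms: none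
Why: Olefin cross-metathesis of the terminal alkene with excess crotonaldehyde releases propene and should give the E-enal under thermodynamic control; ketone and acetate are inert to the ruthenium carbene.

**Step 6**
Reactants: 11
Product: 14 (2R,4aR,8aR)-1,1,4a,6-tetramethyl-5-oxo-1,2,3,4,4a,5,8,8a-octahydronaphthalen-2-yl acetate, via cyclohexane keto-aldehyde Michael adduct 12 (not isolated), via ring B aldol 13 (not isolated)
Conditions: (R)-2-[diphenyl(trimethylsilyloxy)methyl]pyrrolidine (20 mol%), PhCO2H (20 mol%), toluene (0.02 M), 40 °C; then TsOH·H2O (20 mol%), 60 °C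
Reagents that add atoms: none
Why: Proposed new method: the secondary amine condenses with the non-enolisable enal to an E-configured unsaturated iminium ion, the more substituted enol of the ketone (C9=C10) adds through C10 to C5 in a 6-(enolexo)-exo-trig closure that makes ring A, and the C8 enol then attacks the C7 aldehyde (or its iminium ion) in a 6-(enolendo)-exo-trig aldol whose dehydration gives C7=C8 and ring B. The closest known reaction types are the amine-catalysed Michael/aldol-condensation [3+3] annulation of β-keto esters with enals and the acid-promoted Robinson-type Michael reaction of ketones through their more substituted enol; what is new is an unactivated α-branched ketone as the intramolecular donor. C5 is controlled by the catalyst: the diphenyl(silyloxy)methyl group of the R-amine shields one face of the iminium ion, so C10 should attack the other face, which is also the face reached in the chair with the C3 acetate equatorial (matched pair, the substrate bias alone being small). C10 is controlled by the chair-like transition state: the bulky enol unit avoids the syn-axial C4 methyl, so the C10 methyl goes axial and anti to H-5, which is the trans ring fusion. The selectivities needed are C10 and not C8 as Michael donor and C8→C7 and not C6→C9 in the aldol step; both are secured by ring size (six-membered against eight- or four-membered), and the quaternary C4 keeps the enal from forming a dienamine or self-condensing.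

**Step 7**
Reactants: 14
Product: 15 (2R,4aR,8aS)-1,1,4a,6-tetramethyl-5-methylidene-1,2,3,4,4a,5,8,8a-octahydronaphthalen-2-yl acetate
Conditions: Zn, CH2Br2, TiCl4, THF/CH2Cl2, 0 °C → rt
Reagents that add atoms: dibromomethane, BrCBr
Why: Takai–Lombardo methylenation: the small, non-basic geminal dimetallic reagent should add to the hindered C9 ketone without touching the acetate or enolising the enone; no stereocentre is formed.

**Step 8**
Reactants: 15
Product: 17 (2R,4aR,5R,8aS)-5-(hydroxymethyl)-1,1,4a,6-tetramethyl-1,2,3,4,4a,5,8,8a-octahydronaphthalen-2-yl acetate, via B-alkyl-9-BBN adduct 16 (not isolated)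
Conditions: 9-borabicyclo[3.3.1]nonane (9-BBN), THF, 0 °C → rt; then NaBO3·4H2O, H2O, rt
Reagents that add atoms: sodium perborate, [Na+].[O-]OB=O
Why: Hydroboration–oxidation: 9-BBN should add only to the exocyclic 1,1-disubstituted alkene, boron at C11 and hydrogen to C9 from the face opposite the axial C10 methyl, which sets C9 as R with the CH2OH group equatorial; the mild perborate oxidation should spare the acetate.

**Step 9**
Reactants: 17; 18 umbelliferone (7-hydroxy-2H-chromen-2-one)
Product: 19 (2R,4aR,5R,8aS)-1,1,4a,6-tetramethyl-5-{[(2-oxo-2H-chromen-7-yl)oxy]methyl}-1,2,3,4,4a,5,8,8a-octahydronaphthalen-2-yl acetate (target)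
Conditions: PPh3, diisopropyl azodicarboxylate, THF, 0 °C → rt
Reagents that add atoms: none
Why: Mitsunobu etherification of the primary alcohol with the acidic phenol forms the C11–O bond without touching any stereocentre, the lactone or the acetate.

**Compound list**
1 | ethyl 2-methyl-3-oxopentanoate (racemic) | CCC(=O)C(C)C(=O)OCC | starting material
2 | acrolein | C=CC=O | starting material
3 | ethyl 2-methyl-3-oxo-2-(3-oxopropyl)pentanoate (racemic) | CCC(=O)C(C)(CCC=O)C(=O)OCC | intermediate
4 | 3-methylbuta-1,2-diene | CC(C)=C=C | starting material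
5 | (3-methylbut-2-en-1-yl)bis(isopinocampheyl)borane, (+)-α-pinene series | CC(C)=CCB([C@@H]1C[C@@H]2C[C@@H](C2(C)C)[C@H]1C)[C@@H]1C[C@@H]2C[C@@H](C2(C)C)[C@H]1C | intermediate
6 | ethyl 2-[(3R)-3-{[bis(isopinocampheyl)boranyl]oxy}-4,4-dimethylhex-5-en-1-yl]-2-methyl-3-oxopentanoate | CCC(=O)C(C)(CC[C@@H](OB([C@@H]1C[C@@H]2C[C@@H](C2(C)C)[C@H]1C)[C@@H]1C[C@@H]2C[C@@H](C2(C)C)[C@H]1C)C(C)(C)C=C)C(=O)OCC | intermediate
7 | ethyl 2-[(3R)-3-hydroxy-4,4-dimethylhex-5-en-1-yl]-2-methyl-3-oxopentanoate | CCC(=O)C(C)(CC[C@@H](O)C(C)(C)C=C)C(=O)OCC | intermediate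
8 | ethyl 2-[(3R)-3-acetoxy-4,4-dimethylhex-5-en-1-yl]-2-methyl-3-oxopentanoate | CCC(=O)C(C)(CC[C@@H](OC(C)=O)C(C)(C)C=C)C(=O)OCC | intermediate
9 | (4R)-3,3,7-trimethyl-8-oxodec-1-en-4-yl acetate | CCC(=O)C(C)CC[C@@H](OC(C)=O)C(C)(C)C=C | intermediate
10 | (E)-but-2-enal (crotonaldehyde) | C/C=C/C=O | starting material
11 | (2E,5R)-4,4,8-trimethyl-1,9-dioxoundec-2-en-5-yl acetate | CCC(=O)C(C)CC[C@@H](OC(C)=O)C(C)(C)/C=C/C=O | intermediate
12 | (1R,3R,4R)-2,2,4-trimethyl-3-(2-oxoethyl)-4-propanoylcyclohexyl acetate | CC(=O)O[C@@H]1CC[C@@](C)(C(=O)CC)[C@H](CC=O)C1(C)C | intermediate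
13 | (2R,4aR,8aR)-7-hydroxy-1,1,4a,6-tetramethyl-5-oxodecahydronaphthalen-2-yl acetate (epimers at C6 and C7) | CC(=O)O[C@@H]1CC[C@@]2(C)C(=O)C(C)C(O)C[C@@H]2C1(C)C | intermediate
14 | (2R,4aR,8aR)-1,1,4a,6-tetramethyl-5-oxo-1,2,3,4,4a,5,8,8a-octahydronaphthalen-2-yl acetate | CC(=O)O[C@@H]1CC[C@@]2(C)C(=O)C(C)=CC[C@@H]2C1(C)C | intermediate
15 | (2R,4aR,8aS)-1,1,4a,6-tetramethyl-5-methylidene-1,2,3,4,4a,5,8,8a-octahydronaphthalen-2-yl acetate | CC(=O)O[C@@H]1CC[C@@]2(C)C(=C)C(C)=CC[C@@H]2C1(C)C | intermediate
16 | B-alkyl-9-BBN adduct of 15 (boron on the exocyclic carbon) | CC(=O)O[C@@H]1CC[C@@]2(C)[C@H](CB3C4CCCC3CCC4)C(C)=CC[C@@H]2C1(C)C | intermediate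
17 | (2R,4aR,5R,8aS)-5-(hydroxymethyl)-1,1,4a,6-tetramethyl-1,2,3,4,4a,5,8,8a-octahydronaphthalen-2-yl acetate | CC(=O)O[C@@H]1CC[C@@]2(C)[C@H](CO)C(C)=CC[C@@H]2C1(C)C | intermediate
18 | umbelliferone (7-hydroxy-2H-chromen-2-one) | O=c1ccc2ccc(O)cc2o1 | starting material
19 | (2R,4aR,5R,8aS)-1,1,4a,6-tetramethyl-5-{[(2-oxo-2H-chromen-7-yl)oxy]methyl}-1,2,3,4,4a,5,8,8a-octahydronaphthalen-2-yl acetate | CC(=O)O[C@@H]1CC[C@@]2(C)[C@H](COc3ccc4ccc(=O)oc4c3)C(C)=CC[C@@H]2C1(C)C | target

**Total step count:** 9
**Longest linear sequence:** 9 steps (from 1)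

**Steps most likely to fail**

Step 6 (carries the label). The enol of the unactivated ketone may add too slowly to the hindered iminium ion, so that oligomerisation of the enal or simple return to 11 wins, and facial control may erode if an uncatalysed acid pathway takes over. The fallback uses known chemistry, sets out from 11 and returns at 14. Compound 11 would be silylated under equilibrating conditions (TMSOTf, Et3N, CH2Cl2, 0 °C → rt) to the more substituted silyl enol ether (2E,5R)-4,4,8-trimethyl-1-oxo-9-[(trimethylsilyl)oxy]undeca-2,8-dien-5-yl acetate F1; the less substituted regioisomer cannot close a six-membered ring and would come back as 11. TiCl4 (CH2Cl2, −78 °C) would then trigger an intramolecular Mukaiyama–Michael addition under substrate control (chair, acetate equatorial, methyl axial), giving 12 in isolated form after aqueous work-up. TsOH·H2O in toluene at 60 °C would close ring B to 14 in a separate aldol condensation.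

Step 7. Methylene transfer may stall at the C9 carbonyl, which is flanked by the quaternary C10 and the methyl-bearing C8, or the Lewis-acidic medium may isomerise the new diene. The fallback sets out from 14 and returns at 15, replacing carbonyl olefination by addition and elimination. Excess MeLi with CeCl3 (THF, −78 °C) would add methyl to C9 and cleave the acetate at the same time, giving (2R,4aR,8aR)-1,1,4a,5,6-pentamethyl-1,2,3,4,4a,5,8,8a-octahydronaphthalene-2,5-diol F2. Ac2O in pyridine at 0 °C would re-acetylate only the secondary hydroxyl to (2R,4aR,8aR)-5-hydroxy-1,1,4a,5,6-pentamethyl-1,2,3,4,4a,5,8,8a-octahydronaphthalen-2-yl acetate F3. Burgess reagent (benzene, 50 °C) would dehydrate the tertiary allylic alcohol toward the only β-hydrogens available, those of the new methyl, to give 15.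

Step 5. Turnover in the cross-metathesis may be slow because the vinyl group sits on a fully substituted carbon next to the branched acetoxy carbon, so that catalyst decomposition and self-metathesis of crotonaldehyde take over. The fallback sets out from 9 and returns at 11. Ozonolysis (O3, CH2Cl2, −78 °C; then Me2S) would cut the vinyl group to (3R)-2,2,6-trimethyl-1,7-dioxononan-3-yl acetate F4, and a Wittig reaction with (triphenylphosphoranylidene)acetaldehyde (toluene, 80 °C) would give the E-enal 11.

**Further compounds**
F1 | step 6 | (2E,5R)-4,4,8-trimethyl-1-oxo-9-[(trimethylsilyl)oxy]undeca-2,8-dien-5-yl acetate | CCC(O[Si](C)(C)C)=C(C)CC[C@@H](OC(C)=O)C(C)(C)/C=C/C=O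
F2 | step 7 | (2R,4aR,8aR)-1,1,4a,5,6-pentamethyl-1,2,3,4,4a,5,8,8a-octahydronaphthalene-2,5-diol (epimers at C5) | O[C@@H]1CC[C@@]2(C)C(C)(O)C(C)=CC[C@@H]2C1(C)C
F3 | step 7 | (2R,4aR,8aR)-5-hydroxy-1,1,4a,5,6-pentamethyl-1,2,3,4,4a,5,8,8a-octahydronaphthalen-2-yl acetate (epimers at C5) | CC(=O)O[C@@H]1CC[C@@]2(C)C(C)(O)C(C)=CC[C@@H]2C1(C)C
F4 | step 5 | (3R)-2,2,6-trimethyl-1,7-dioxononan-3-yl acetate | CCC(=O)C(C)CC[C@@H](OC(C)=O)C(C)(C)C=O
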